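This closed, stirred, isothermal vessel starts with substrate, and I follow one molecule of it through its forks.

| flask | substrate | remark | time |
|---|---|---|---|
| grey | 0.80 M | the very flask that is asked about, followed so far |  |
| flask | 0.80 M |  | 2.5 d |

grey run (percent of the substrate charged)

| time / h | intermediate / % | target / % | substrate / % |
|---|---|---|---|
| 1.33 | 32.4 | 30.8 | 16.1 |
| 2.50 | 32.9 | 32.5 | 3.9 |
| 4.00 | 30.3 | 29.5 | 0.5 |
| 5.00 | 26.2 | 30.6 | 0.1 |
| 6.00 | 24.7 | 25.5 | 1.3 |
| 8.00 | 23.0 | 22.0 | 0.8 |

(each reading ± 1 percentage point)

- time up to 2.5 d at which intermediate stands highest
- the amount of intermediate, in percent of the substrate charged, at that time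



In the grey run, which is this flask followed so far, [substrate] at 2.50 h gives a departure rate of 1.30 h⁻¹. Intermediate and target stand close there, 32.9% against 32.5%, so I treat them as one pair and give the molecule an even chance of being intermediate. Once [substrate] in the grey run reads 0.5%, the pair shrinks from 59.8% to 45.0% by 8.00 h, a leak I read as 0.0711 h⁻¹. A first-order feed and leak peak at the logarithm of their ratio over their difference, here 0.0987 d. The even split times survival to that time gives 0.423, the peak chance, meaning the chance that a molecule which has entered the pair stands as intermediate at the peak.

I still need the entry chance, the selectivity of the first fork. The pair over the substrate consumed at 2.50 h in the grey run gives 0.681, hence a peak of 28.8%, which is lower than the reading of 32.9%. That link is weak, since those molecules have already leaked for about 1.73 h. Restoring the leak gives 0.770, so I commit to 32.5% at 0.0987 d.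

The forecast puts the peak earlier than I do, at 0.09 d, and higher, at 33.3%, and it notes: “Intermediate and target appear in nearly equal amounts”.

The flask peaks at 0.0870 d with 33.5%.

    substrate → intermediate (k = 0.0200 min⁻¹)
    intermediate ⇌ target (K = 1.00, k = 0.100 min⁻¹)
    intermediate ⇌ isomer of the product (K = 44.0, k = 0.00300 min⁻¹)
    substrate + target → side product (k = 0.00100 M⁻¹ min⁻¹)
    2 substrate → self-condensation product (k = 0.00530 M⁻¹ min⁻¹)

Self-condensation product holds 16.6% of the charge at 2.50 d, counted in substrate charged, so taking the rest as the entry chance, side product at 1.14% set aside, and multiplying by the peak chance gives 35.3% for this flask. The neighbour flask, charged with 0.20 M of substrate, holds 4.95% of self-condensation product at 2.50 d. The same reckoning, with the peak chance held at its value from the grey run, gives 40.2% there, and intermediate in that neighbour flask peaks at 38.3%.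

The data are simulated for an exercise; scatter was added.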